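## The problem

The target is a 2,2-dimethyl-2H-chromene whose benzene ring (ring A: C4a, C5, C6, C7, C8, C8a) is fully substituted: the pyran oxygen O1 at C8a, a prenyl group at C8, a methoxy group at C7, a 2-(4-hydroxyphenyl)-1,2-dioxoethyl group at C6, a free hydroxyl at C5 and the pyran carbon C4 at C4a. There is no stereocentre, so nothing has to be set or relayed, and the difficulty is purely regiochemical. Three oxygens in a 1,3,5-relationship must be told apart (ring ether, methyl ether, free phenol) and three different carbon substituents must be placed between them, so any approach from a symmetric trioxygenated benzene has to win several selective O- and C-functionalisations in a row. The functional groups are fragile in complementary ways: the prenyl and chromene alkenes do not tolerate strong acid, electrophilic oxidants or hydrogenation, and the 1,2-dione is sensitive to base and nucleophiles. A free phenol ortho to an alkyne, the natural precursor of the dione, closes readily to a benzofuran, so the phenols must stay masked until the dione is in place and the last unmasking has to be mild and non-acidic. The feature that invites a benzannulation is the strict alternation of oxygen and carbon around ring A. A phenolic oxygen at C8a, a carbon substituent at C8 and an alkoxy group at C7 are exactly what a ketene carbon and the two carbons of an alkoxyalkyne deliver. The second meta oxygen, at C5, sits where the 3-substituent of a cyclobutenone ends up, so each oxygen can be born with its own substituent (H, Me, silyl).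

## Retrosynthesis

Atom labels follow the chromene numbering of the target.

**23 from 22 (two O–Si bonds).** Both phenols are masked as triisopropylsilyl ethers. Acetal, benzyl or methyl protection would need acid, hydrogenolysis or Lewis acid, each of which threatens the prenyl group, the chromene or the C7 methyl ether. Two silyl ethers fall together to buffered fluoride. The forward step only has to keep the dione away from strong base.

**22 from 21 (the two C=O bonds).** The dione is traced back to a diarylalkyne. Direct acylation of ring A with an arylglyoxylic acid derivative would need Lewis acid on an acid-sensitive substrate, whereas an alkyne is inert until it is wanted. The forward reaction must oxidise the alkyne and leave two alkenes untouched, which points to a nucleophilic oxidant under gold catalysis.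

**21 from 15 and 20, and 15 from 14 (C6–C(sp) bond, then C6–I).**
- Carrying the arylethynyl group through the annulation, on the cyclobutenone carbon that becomes C6, would save two steps. At the vinylcyclobutenone stage (the stage of 8), however, that carbon is sp3 and would hold both the alkyne and the siloxyvinyl group.
- Ring opening can turn either group toward the ketene, and donor-substituted, bulky groups prefer to turn outward. A ketene with a cis alkynyl group is the substrate of a Moore cyclisation to diradical-derived products.
- With hydrogen on that carbon this leak does not exist. The price is an iodination and a Sonogashira coupling, but C6 is the only aromatic C–H of 14 and is activated by all three oxygens, so position is not in question.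
- Alkyne 20 comes from 4-iodophenol 16 through 17 and 19, using ethynyltrimethylsilane 18.

**14 from 11 and 12 (O1–C2 and C4–C4a bonds).** The pyran is removed as prenal 12. Phenol 11 has one free hydroxyl and only one free ortho carbon, because the other carries the prenyl group, so only one chromene can form. This removes a ring and five carbons. The forward step must bring about ortho C–C bond formation without acid strong enough to cyclise the ortho-prenylphenol to a chroman.

**11 from 2 and 6 (C8–C8a and C6–C7 bonds; ring A).** This is the key cut. Ring A is opened into a four-carbon cyclobutenone 2 (C8a, C6, C5, C4a) and a two-carbon ynol ether 6 (C7, C8).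
- Against any functionalisation of a preformed trioxygenated arene, this cut fixes the whole substitution pattern by mechanism. The ketene carbon becomes the only free phenol, the ynol ether carbon arrives as the methyl ether and the cyclobutenone C3 oxygen arrives silylated.
- Both precursors are small, achiral and one step from commercial materials.
- The forward reaction has to open a push–pull stabilised cyclobutenone thermally and to add the ynol ether with the ketene carbon bonding to the prenyl-bearing alkyne carbon.

**2 from 1, and 6 from 3 and 4 by way of 5.** Cyclobutenone 2 is the O-silyl derivative of cyclobutane-1,3-dione 1. Alkyne 6 is cut at the propargylic C–C bond into prenyl bromide 4 and sodium methoxyacetylide 5, itself made in the flask from chloroacetal 3.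

## Roads not taken

**Alternative 1: oxalyl linchpin.**
- Cut: both bonds flanking the two-carbon dione (C6–CO and CO–aryl); no ring is formed.
- Forward step: the C6-metalated chromene 6-lithio-7-methoxy-5-(methoxymethoxy)-2,2-dimethyl-8-(3-methylbut-2-enyl)-2H-chromene A3 adds to 1,4-dimethylpiperazine-2,3-dione A2. The tetrahedral adduct is treated in the same pot with 4-(methoxymethoxy)phenyllithium A4, and work-up releases 1-[7-methoxy-5-(methoxymethoxy)-2,2-dimethyl-8-(3-methylbut-2-en-1-yl)-2H-chromen-6-yl]-2-[4-(methoxymethoxy)phenyl]ethane-1,2-dione A1, the bis(methoxymethyl) ether of the target.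
- Merits: diamide A2 takes up A3 and then A4 one after the other, so the dione arrives at the right oxidation level with no oxidant ever meeting the two alkenes, and the coupling is highly convergent. In the end-game this road is shorter than the chosen one, which spends three steps on the same two carbons: iodination, coupling and oxidation.
- Weak points: the whole regiochemical problem is moved into the synthesis of A3, whose three oxygens would have to be differentiated on a symmetric trioxygenated benzene. A3 is a di-ortho-substituted aryllithium adding to a hindered diamide. The two acetal groups of A1 must then be removed with acid beside a prenyl group and a chromene.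
- Comparison: the chosen plan sets against the shorter end-game a ring A whose pattern is fixed by the mechanism of its formation, and a fluoride-only deprotection. The linchpin is kept as the fallback for step 10.

**Alternative 2: Alder–Rickert aromatisation.**
- Cut: C5–C6 and C7–C8.
- Forward step: 1-(4-methoxybenzyloxy)-3-(tert-butyldimethylsiloxy)-4-(3-methylbut-2-enyl)cyclohexa-1,3-diene A6 and 1,1,4-trimethoxy-1-[4-(methoxymethoxy)phenyl]but-3-yn-2-one A7 undergo a Diels–Alder addition. The bicyclic adduct loses ethene A8 to give 1-[4-hydroxy-2-methoxy-6-(4-methoxybenzyloxy)-3-(3-methylbut-2-enyl)phenyl]-2,2-dimethoxy-2-[4-(methoxymethoxy)phenyl]ethanone A5.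
- Merits: ring A is formed with the complete C6 side chain already in place as a ketal-protected dione, and the three oxygens are differentiated. Both donors of A6 and the acyl group of A7 polarise the partners the same way. In convergence this is better than the chosen plan, which adds the C6 chain after the ring.
- Weak points: A7 is a push–pull alkyne and a reluctant dienophile. Both diene termini of A6 are fully substituted. Cycloaddition and the loss of A8 need high temperature, at which a cross-conjugated dienol ether can shift hydrogen or aromatise. The regiodefined preparation of A6 is not trivial. A5 then needs three different unmaskings beside electron-rich alkenes: the 4-methoxybenzyl ether, the ketal and the acetal, two of them acidic and one oxidative or acidic.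
- Comparison: the chosen plan offers a key step whose partners are matched in polarity (electrophilic ketene, nucleophilic ynol ether) and a single fluoride deprotection.

**Alternative 3: pyrone-to-phloroglucinol ring transformation.**
- Cut: C4a–C5.
- Forward step: magnesium dimethoxide A11 in its parent alcohol opens 3-{2,2-dimethoxy-2-[4-(methoxymethoxy)phenyl]acetyl}-4-methoxy-6-methyl-5-(3-methylbut-2-enyl)-2H-pyran-2-one A10 to a chelated triketo ester. The methyl ketone enolate then attacks the ester carbonyl and gives 1-[2,4-dihydroxy-6-methoxy-5-(3-methylbut-2-enyl)phenyl]-2,2-dimethoxy-2-[4-(methoxymethoxy)phenyl]ethanone A9.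
- Merits: a mild, biomimetic Claisen closure with the cheap base A11, the acyl chain in place and the C7 methyl ether secured. It is probably the shortest way to a fully substituted ring A.
- Weak points: A9 has two free phenols, at C5 and at C8a, on either side of the only free ring carbon. The chromene annulation can close on either oxygen, and only the hydrogen bond of the C5 hydroxyl to the ketone tells them apart. A10 itself needs C-acylation, C-prenylation and selective O-methylation of a hydroxypyrone. The ketal must finally be hydrolysed with acid.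
- Comparison: the chosen plan is longer but differentiates all three oxygens unambiguously and keeps acid out of the end-game.

Key step: step 3

Assumption: cyclobutane-1,3-dione (1) is treated as a commercial reagent; it reacts through its enol form, 3-hydroxycyclobut-2-enone.

## Route

Step 1
Reactants: 1 cyclobutane-1,3-dione
Product: 2 3-[(triisopropylsilyl)oxy]cyclobut-2-en-1-one
Conditions: i-Pr3SiOTf (1.05 equiv), Et3N (1.2 equiv), CH2Cl2, −78 to 0 °C
Reagents that add atoms: triisopropylsilyl trifluoromethanesulfonate, CC(C)[Si](OS(=O)(=O)C(F)(F)F)(C(C)C)C(C)C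
Why: O-silylation of a cyclic 1,3-diketone; the strongly acidic enol is silylated on oxygen by the hard silyl triflate to give a vinylogous silyl ester. The bulky triisopropylsilyl group is chosen so that this oxygen (the future C5–OH) survives every later step until fluoride is applied.

Step 2
Reactants: 3 chloroacetaldehyde dimethyl acetal (2-chloro-1,1-dimethoxyethane); 4 1-bromo-3-methylbut-2-ene
Product: 6 1-methoxy-5-methylhex-4-en-1-yne, via sodium methoxyacetylide 5 (not isolated)
Conditions: NaNH2 (3.0 equiv), liq. NH3, −33 °C; then 4, −33 °C to rt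
Reagents that add atoms: none
Why: Twofold elimination (methanol, then HCl) from the chloroacetal with NaNH2 is the classical alkoxyacetylene synthesis and leaves the sodium acetylide, which displaces the primary allylic bromide by SN2. Exactly three equivalents of amide are used so that no free base remains to isomerise the skipped enyne; the methyl ynol ether cannot lose an alkene by retro-ene reaction on later heating.

Step 3
Reactants: 2 3-[(triisopropylsilyl)oxy]cyclobut-2-en-1-one; 6 1-methoxy-5-methylhex-4-en-1-yne
Product: 11 3-methoxy-2-(3-methylbut-2-en-1-yl)-5-[(triisopropylsilyl)oxy]phenol, via siloxyvinylketene 7 (not isolated), via vinylcyclobutenone adduct 8 (not isolated), via dienylketene 9 (not isolated), via cyclohexadienone tautomer 10 (not isolated)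
Conditions: 6 (1.5 equiv), PhMe, sealed tube, 80 °C then 140 °C
Reagents that add atoms: none
Why: Heating opens cyclobutenone 2 by 4π electrocyclic cleavage to siloxyvinylketene 7, whose electrophilic carbonyl carbon is attacked by the nucleophilic, prenyl-bearing carbon of ynol ether 6 in a regiospecific (2+2) cycloaddition that forms the C8–C8a and C6–C7 bonds and gives vinylcyclobutenone 8. A second 4π opening gives dienylketene 9, ring A closes by thermal disrotatory 6π electrocyclisation to cyclohexadienone 10 (C4a–C8a bond), and tautomerisation gives phenol 11. The closest known reaction is the Danheiser benzannulation of cyclobutenones with alkoxy- and siloxyalkynes; the 3-siloxy group on the cyclobutenone is the extension, and as part of a vinylogous ester it is expected to raise the temperature of the first ring opening, hence the second heating stage. No stereocentre survives, since the sp3 carbon of 8 becomes aromatic. The regiochemistry needed (ketene carbon to the prenyl-bearing alkyne carbon) is secured by the methoxy group, which polarises the alkyne so that its oxygen-bearing carbon ends up meta to the new hydroxyl. Chemoselectivity for the ynol ether over the prenyl alkene follows from the far higher nucleophilicity of the former toward ketenes. Because the sp3 carbon of 8 carries only hydrogen besides the vinyl group, a ring opening that turns the vinyl group outward gives a ketene that can only reclose, so all material should drain through 9. The ketene carbon becomes the only free phenol (the future O1), the ynol ether carbon becomes C7–OMe and the siloxy carbon becomes C5, so the three oxygens are differentiated from the start.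

Step 4
Reactants: 11 3-methoxy-2-(3-methylbut-2-en-1-yl)-5-[(triisopropylsilyl)oxy]phenol; 12 3-methylbut-2-enal
Product: 14 triisopropyl{[7-methoxy-2,2-dimethyl-8-(3-methylbut-2-en-1-yl)-2H-chromen-5-yl]oxy}silane, via ortho-quinone methide 13 (not isolated)
Conditions: 12 (2 equiv), ethylenediammonium diacetate (20 mol%), PhMe, 110 °C
Reagents that add atoms: none
Why: Amine-catalysed condensation of the enal (as its iminium ion) at the free ortho carbon of the electron-rich phenol gives ortho-quinone methide 13, which closes by oxa-6π electrocyclisation to the 2H-chromene, a formal (3+3) chromene annulation of a phenol with an enal. The other ortho carbon carries the prenyl group and an adduct at the para carbon cannot close a pyran and should revert, so only one chromene can form; the near-neutral medium avoids acid-induced chroman formation from the ortho-prenylphenol.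

Step 5
Reactants: 14 triisopropyl{[7-methoxy-2,2-dimethyl-8-(3-methylbut-2-en-1-yl)-2H-chromen-5-yl]oxy}silane
Product: 15 {[6-iodo-7-methoxy-2,2-dimethyl-8-(3-methylbut-2-en-1-yl)-2H-chromen-5-yl]oxy}triisopropylsilane
Conditions: NIS (1.05 equiv), MeCN, 0 °C, dark
Reagents that add atoms: N-iodosuccinimide, O=C1CCC(=O)N1I
Why: Electrophilic aromatic iodination at C6, the only aromatic C–H, which is ortho to two oxygens and para to the third. Without added acid or an external nucleophile, iodonium transfer to the alkenes is reversible whereas substitution on the arene is not.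

Step 6
Reactants: 16 4-iodophenol
Product: 17 (4-iodophenoxy)triisopropylsilane
Conditions: i-Pr3SiCl (1.1 equiv), imidazole (2 equiv), DMF, rt
Reagents that add atoms: chlorotriisopropylsilane, CC(C)[Si](Cl)(C(C)C)C(C)C
Why: Standard imidazole-promoted silylation of a phenol. The same silyl group as at C5 is chosen so that both fall in one final step.

Step 7
Reactants: 17 (4-iodophenoxy)triisopropylsilane; 18 ethynyltrimethylsilane
Product: 19 triisopropyl{4-[(trimethylsilyl)ethynyl]phenoxy}silane
Conditions: 18 (1.2 equiv), Pd(PPh3)2Cl2 (2 mol%), CuI (4 mol%), Et3N, THF, rt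
Reagents that add atoms: none
Why: Sonogashira coupling of an unhindered aryl iodide with a silyl-capped acetylene; the C-silyl cap prevents double coupling.

Step 8
Reactants: 19 triisopropyl{4-[(trimethylsilyl)ethynyl]phenoxy}silane
Product: 20 (4-ethynylphenoxy)triisopropylsilane
Conditions: K2CO3 (0.2 equiv), MeOH/THF, 0 °C
Reagents that add atoms: none
Why: Base-catalysed methanolysis of the C(sp)–SiMe3 bond is fast, whereas the hindered aryl triisopropylsilyl ether is attacked much more slowly under the same brief, cold conditions.

Step 9
Reactants: 15 {[6-iodo-7-methoxy-2,2-dimethyl-8-(3-methylbut-2-en-1-yl)-2H-chromen-5-yl]oxy}triisopropylsilane; 20 (4-ethynylphenoxy)triisopropylsilane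
Product: 21 7-methoxy-2,2-dimethyl-8-(3-methylbut-2-en-1-yl)-5-[(triisopropylsilyl)oxy]-6-({4-[(triisopropylsilyl)oxy]phenyl}ethynyl)-2H-chromene
Conditions: 20 (1.3 equiv), Pd(PPh3)2Cl2 (5 mol%), CuI (10 mol%), Et3N/THF, 60 °C, degassed
Reagents that add atoms: none
Why: Sonogashira coupling. Oxidative addition of the electron-rich, di-ortho-substituted aryl iodide to zerovalent palladium is slower than usual, which the iodide leaving group and gentle heating compensate; degassing suppresses oxidative dimerisation of 20.

Step 10
Reactants: 21 7-methoxy-2,2-dimethyl-8-(3-methylbut-2-en-1-yl)-5-[(triisopropylsilyl)oxy]-6-({4-[(triisopropylsilyl)oxy]phenyl}ethynyl)-2H-chromene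
Product: 22 1-{7-methoxy-2,2-dimethyl-8-(3-methylbut-2-en-1-yl)-5-[(triisopropylsilyl)oxy]-2H-chromen-6-yl}-2-{4-[(triisopropylsilyl)oxy]phenyl}ethane-1,2-dione
Conditions: Ph3PAuNTf2 (5 mol%), 2,6-dichloropyridine N-oxide (2.5 equiv), ClCH2CH2Cl, 60 °C
Reagents that add atoms: 2,6-dichloropyridine N-oxide, [O-][n+]1c(Cl)cccc1Cl
Why: Gold-catalysed double oxidation of a diarylalkyne: the N-oxide adds to the gold-activated alkyne, N–O cleavage gives an α-oxo gold carbene, and a second N-oxide oxidises the carbene carbon to the second carbonyl. N-oxides do not oxidise isolated alkenes, both phenols are silylated so no benzofuran can form from a free hydroxyl, and the weakly basic 2,6-dichloropyridine released does not require an acid additive.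

Step 11
Reactants: 22 1-{7-methoxy-2,2-dimethyl-8-(3-methylbut-2-en-1-yl)-5-[(triisopropylsilyl)oxy]-2H-chromen-6-yl}-2-{4-[(triisopropylsilyl)oxy]phenyl}ethane-1,2-dione
Product: 23 1-[5-hydroxy-7-methoxy-2,2-dimethyl-8-(3-methylbut-2-en-1-yl)-2H-chromen-6-yl]-2-(4-hydroxyphenyl)ethane-1,2-dione
Conditions: Bu4NF (2.2 equiv), AcOH (2.2 equiv), THF, 0 °C
Reagents that add atoms: none
Why: Fluoride cleaves both aryl silyl ethers in one operation. Acetic acid keeps the phenoxide concentration low and so protects the base-sensitive 1,2-dione, and no acid strong enough to touch the prenyl group or the chromene is present.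

## Compound list

1 | cyclobutane-1,3-dione | O=C1CC(=O)C1 | starting material
2 | 3-[(triisopropylsilyl)oxy]cyclobut-2-en-1-one | O=C1CC(O[Si](C(C)C)(C(C)C)C(C)C)=C1 | intermediate
3 | chloroacetaldehyde dimethyl acetal (2-chloro-1,1-dimethoxyethane) | COC(CCl)OC | starting material
4 | 1-bromo-3-methylbut-2-ene | CC(C)=CCBr | starting material
5 | sodium methoxyacetylide | COC#C[Na] | intermediate
6 | 1-methoxy-5-methylhex-4-en-1-yne | COC#CCC=C(C)C | intermediate
7 | 3-[(triisopropylsilyl)oxy]buta-1,3-dien-1-one (siloxyvinylketene) | C=C(O[Si](C(C)C)(C(C)C)C(C)C)C=C=O | intermediate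
8 | 3-methoxy-2-(3-methylbut-2-en-1-yl)-4-{1-[(triisopropylsilyl)oxy]ethenyl}cyclobut-2-en-1-one (racemic) | COC1=C(CC=C(C)C)C(=O)C1C(=C)O[Si](C(C)C)(C(C)C)C(C)C | intermediate
9 | (3E)-3-methoxy-2-(3-methylbut-2-en-1-yl)-5-[(triisopropylsilyl)oxy]hexa-1,3,5-trien-1-one (ketene and siloxyvinyl group cis) | O=C=C(CC=C(C)C)/C(OC)=C\C(=C)O[Si](C(C)C)(C(C)C)C(C)C | intermediate
10 | 3-methoxy-2-(3-methylbut-2-en-1-yl)-5-[(triisopropylsilyl)oxy]cyclohexa-2,4-dien-1-one | O=C1CC(O[Si](C(C)C)(C(C)C)C(C)C)=CC(OC)=C1CC=C(C)C | intermediate
11 | 3-methoxy-2-(3-methylbut-2-en-1-yl)-5-[(triisopropylsilyl)oxy]phenol | COc1cc(O[Si](C(C)C)(C(C)C)C(C)C)cc(O)c1CC=C(C)C | intermediate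
12 | 3-methylbut-2-enal | CC(C)=CC=O | starting material
13 | 3-methoxy-2-(3-methylbut-2-en-1-yl)-6-(3-methylbut-2-en-1-ylidene)-5-[(triisopropylsilyl)oxy]cyclohexa-2,4-dien-1-one (exocyclic alkene geometry not defined) | O=C1C(CC=C(C)C)=C(OC)C=C(O[Si](C(C)C)(C(C)C)C(C)C)C1=CC=C(C)C | intermediate
14 | triisopropyl{[7-methoxy-2,2-dimethyl-8-(3-methylbut-2-en-1-yl)-2H-chromen-5-yl]oxy}silane | COc1cc(O[Si](C(C)C)(C(C)C)C(C)C)c2C=CC(C)(C)Oc2c1CC=C(C)C | intermediate
15 | {[6-iodo-7-methoxy-2,2-dimethyl-8-(3-methylbut-2-en-1-yl)-2H-chromen-5-yl]oxy}triisopropylsilane | COc1c(I)c(O[Si](C(C)C)(C(C)C)C(C)C)c2C=CC(C)(C)Oc2c1CC=C(C)C | intermediate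
16 | 4-iodophenol | Oc1ccc(I)cc1 | starting material
17 | (4-iodophenoxy)triisopropylsilane | CC(C)[Si](Oc1ccc(I)cc1)(C(C)C)C(C)C | intermediate
18 | ethynyltrimethylsilane | C#C[Si](C)(C)C | starting material
19 | triisopropyl{4-[(trimethylsilyl)ethynyl]phenoxy}silane | CC(C)[Si](Oc1ccc(C#C[Si](C)(C)C)cc1)(C(C)C)C(C)C | intermediate
20 | (4-ethynylphenoxy)triisopropylsilane | CC(C)[Si](Oc1ccc(C#C)cc1)(C(C)C)C(C)C | intermediate
21 | 7-methoxy-2,2-dimethyl-8-(3-methylbut-2-en-1-yl)-5-[(triisopropylsilyl)oxy]-6-({4-[(triisopropylsilyl)oxy]phenyl}ethynyl)-2H-chromene | COc1c(C#Cc3ccc(O[Si](C(C)C)(C(C)C)C(C)C)cc3)c(O[Si](C(C)C)(C(C)C)C(C)C)c2C=CC(C)(C)Oc2c1CC=C(C)C | intermediate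
22 | 1-{7-methoxy-2,2-dimethyl-8-(3-methylbut-2-en-1-yl)-5-[(triisopropylsilyl)oxy]-2H-chromen-6-yl}-2-{4-[(triisopropylsilyl)oxy]phenyl}ethane-1,2-dione | COc1c(C(=O)C(=O)c3ccc(O[Si](C(C)C)(C(C)C)C(C)C)cc3)c(O[Si](C(C)C)(C(C)C)C(C)C)c2C=CC(C)(C)Oc2c1CC=C(C)C | intermediate
23 | 1-[5-hydroxy-7-methoxy-2,2-dimethyl-8-(3-methylbut-2-en-1-yl)-2H-chromen-6-yl]-2-(4-hydroxyphenyl)ethane-1,2-dione | COc1c(CC=C(C)C)c2c(c(O)c1C(=O)C(=O)c1ccc(O)cc1)C=CC(C)(C)O2 | target

## Step count and risks

Total: 11 steps. Longest linear sequence: 7 steps (steps 1, 3, 4, 5, 9, 10, 11; the branch through step 2 is equally long, the aryl alkyne branch through steps 6–8 has 6).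

**Step 3 (key step).** The most likely failure is a sluggish first ring opening of the push–pull stabilised cyclobutenone. At the temperature then required, oligomerisation of the ynol ether, dimerisation of the ketene or O-acylation of the product phenol by the ketene could overtake the annulation. The fallback gives up ring construction and builds 11 on a preformed arene; it sets out from bromide 4 and comes back at 11.
- The arene is commercial 5-methoxybenzene-1,3-diol F1.
- F1 is monosilylated with i-Pr3SiCl and imidazole to 3-methoxy-5-[(triisopropylsilyl)oxy]phenol F2.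
- F2 is protected with chloromethyl methyl ether and i-Pr2NEt as [3-methoxy-5-(methoxymethoxy)phenoxy]triisopropylsilane F3.
- F3 is deprotonated by n-BuLi between the two coordinating ether groups to give {2-methoxy-6-(methoxymethoxy)-4-[(triisopropylsilyl)oxy]phenyl}lithium F4.
- F4 is transmetalated with CuBr·SMe2 and alkylated with 4 to give [3-methoxy-5-(methoxymethoxy)-4-(3-methylbut-2-en-1-yl)phenoxy]triisopropylsilane F5.
- F5 loses the acetal on brief treatment with HCl in MeOH and returns 11.
- This sequence relies on statistical monosilylation of a symmetric diol and on directed metalation for the regiochemistry.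

**Step 10.** The gold-activated alkyne or the α-oxo gold carbene could be intercepted by the flanking methoxy or siloxy oxygen (cyclisation with methyl or silyl transfer toward a benzofuran or benzofuranone). The two ortho substituents could also slow coordination so far that the catalyst decays first. The fallback forms the dione without any oxidation; it sets out from iodide 15 and aryl iodide 17 and comes back at 22, bypassing 20 and 21.
- Iodine–magnesium exchange on 15 with i-PrMgCl·LiCl gives chloro{7-methoxy-2,2-dimethyl-8-(3-methylbut-2-en-1-yl)-5-[(triisopropylsilyl)oxy]-2H-chromen-6-yl}magnesium F6.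
- F6 adds once to 1,4-dimethylpiperazine-2,3-dione A2 and gives the chloromagnesium salt of 3-hydroxy-1,4-dimethyl-3-{7-methoxy-2,2-dimethyl-8-(3-methylbut-2-en-1-yl)-5-[(triisopropylsilyl)oxy]-2H-chromen-6-yl}piperazin-2-one F7.
- F7 persists as its tetrahedral salt while the same exchange on 17 gives chloro{4-[(triisopropylsilyl)oxy]phenyl}magnesium F8.
- F8 adds to the remaining amide carbonyl of the first adduct and gives the bis(chloromagnesium) salt of 2-{7-methoxy-2,2-dimethyl-8-(3-methylbut-2-en-1-yl)-5-[(triisopropylsilyl)oxy]-2H-chromen-6-yl}-1,4-dimethyl-3-{4-[(triisopropylsilyl)oxy]phenyl}piperazine-2,3-diol F9.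
- F9 collapses in mild aqueous acid, which releases the diamine and 22.

**Step 5.** Iodonium transfer to the electron-rich chromene C3=C4 bond or to the prenyl alkene could compete with substitution on the arene. The fallback uses a weaker carbon electrophile and builds the alkyne from the ring outward; it sets out from 14 and 17 and comes back at 21.
- Vilsmeier–Haack formylation of 14 with POCl3 and DMF gives 7-methoxy-2,2-dimethyl-8-(3-methylbut-2-en-1-yl)-5-[(triisopropylsilyl)oxy]-2H-chromene-6-carbaldehyde F10.
- F10 is homologated in an Ohira–Bestmann reaction with dimethyl (1-diazo-2-oxopropyl)phosphonate, K2CO3 and MeOH to {[6-ethynyl-7-methoxy-2,2-dimethyl-8-(3-methylbut-2-en-1-yl)-2H-chromen-5-yl]oxy}triisopropylsilane F11.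
- F11 is joined to 17 by Sonogashira coupling and gives 21.

**Step 4.** Condensation at the ortho carbon, which is flanked by the hydroxyl and the bulky siloxy group, may be slow for a monophenol. Prenal self-condensation or unproductive attack at the para carbon would then consume the aldehyde. The fallback makes the C–C bond intramolecularly; it sets out from 11 and comes back at 14.
- O-Alkylation of 11 with 3-chloro-3-methylbut-1-yne, catalytic CuCl2 and DBU in MeCN at 0 °C gives triisopropyl{3-methoxy-5-[(2-methylbut-3-yn-2-yl)oxy]-4-(3-methylbut-2-en-1-yl)phenoxy}silane F12.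
- F12 is heated in xylene and gives 14 by aromatic Claisen rearrangement to the only free ortho carbon, hydrogen shift and oxa-6π closure.

**Step 2.** Residual amide base could isomerise the skipped enyne to conjugated or allenic isomers, or could eliminate HBr from the allylic bromide before alkylation. The fallback avoids amide bases and ammonia; it sets out from 4 and comes back at 6.
- Trichloroethylene with KH and methanol in THF gives (E)-1,2-dichloro-1-methoxyethene F13.
- F13 is converted by two equivalents of n-BuLi at −78 °C into lithium methoxyacetylide F14.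
- F14 is alkylated with 4 in THF with DMPU and gives 6.

## Further compounds

F1 | step 3 | 5-methoxybenzene-1,3-diol | COc1cc(O)cc(O)c1
F2 | step 3 | 3-methoxy-5-[(triisopropylsilyl)oxy]phenol | COc1cc(O)cc(O[Si](C(C)C)(C(C)C)C(C)C)c1
F3 | step 3 | [3-methoxy-5-(methoxymethoxy)phenoxy]triisopropylsilane | COCOc1cc(OC)cc(O[Si](C(C)C)(C(C)C)C(C)C)c1
F4 | step 3 | {2-methoxy-6-(methoxymethoxy)-4-[(triisopropylsilyl)oxy]phenyl}lithium | [Li]c1c(OC)cc(O[Si](C(C)C)(C(C)C)C(C)C)cc1OCOC
F5 | step 3 | [3-methoxy-5-(methoxymethoxy)-4-(3-methylbut-2-en-1-yl)phenoxy]triisopropylsilane | COCOc1cc(O[Si](C(C)C)(C(C)C)C(C)C)cc(OC)c1CC=C(C)C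
F6 | step 10 | chloro{7-methoxy-2,2-dimethyl-8-(3-methylbut-2-en-1-yl)-5-[(triisopropylsilyl)oxy]-2H-chromen-6-yl}magnesium | Cl[Mg]c1c(OC)c(CC=C(C)C)c2OC(C)(C)C=Cc2c1O[Si](C(C)C)(C(C)C)C(C)C
F7 | step 10 | chloromagnesium salt of 3-hydroxy-1,4-dimethyl-3-{7-methoxy-2,2-dimethyl-8-(3-methylbut-2-en-1-yl)-5-[(triisopropylsilyl)oxy]-2H-chromen-6-yl}piperazin-2-one (racemic) | CN1CCN(C)C(O[Mg]Cl)(C1=O)c1c(OC)c(CC=C(C)C)c2OC(C)(C)C=Cc2c1O[Si](C(C)C)(C(C)C)C(C)C
F8 | step 10 | chloro{4-[(triisopropylsilyl)oxy]phenyl}magnesium | Cl[Mg]c1ccc(O[Si](C(C)C)(C(C)C)C(C)C)cc1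
F9 | step 10 | bis(chloromagnesium) salt of 2-{7-methoxy-2,2-dimethyl-8-(3-methylbut-2-en-1-yl)-5-[(triisopropylsilyl)oxy]-2H-chromen-6-yl}-1,4-dimethyl-3-{4-[(triisopropylsilyl)oxy]phenyl}piperazine-2,3-diol (diastereomer mixture) | CN1CCN(C)C(O[Mg]Cl)(c2ccc(O[Si](C(C)C)(C(C)C)C(C)C)cc2)C1(O[Mg]Cl)c1c(OC)c(CC=C(C)C)c2OC(C)(C)C=Cc2c1O[Si](C(C)C)(C(C)C)C(C)C
F10 | step 5 | 7-methoxy-2,2-dimethyl-8-(3-methylbut-2-en-1-yl)-5-[(triisopropylsilyl)oxy]-2H-chromene-6-carbaldehyde | COc1c(C=O)c(O[Si](C(C)C)(C(C)C)C(C)C)c2C=CC(C)(C)Oc2c1CC=C(C)C
F11 | step 5 | {[6-ethynyl-7-methoxy-2,2-dimethyl-8-(3-methylbut-2-en-1-yl)-2H-chromen-5-yl]oxy}triisopropylsilane | COc1c(C#C)c(O[Si](C(C)C)(C(C)C)C(C)C)c2C=CC(C)(C)Oc2c1CC=C(C)C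
F12 | step 4 | triisopropyl{3-methoxy-5-[(2-methylbut-3-yn-2-yl)oxy]-4-(3-methylbut-2-en-1-yl)phenoxy}silane | COc1cc(O[Si](C(C)C)(C(C)C)C(C)C)cc(OC(C)(C)C#C)c1CC=C(C)C
F13 | step 2 | (E)-1,2-dichloro-1-methoxyethene | CO/C(Cl)=C\Cl
F14 | step 2 | lithium methoxyacetylide | COC#C[Li]
A1 | alternative 1 | 1-[7-methoxy-5-(methoxymethoxy)-2,2-dimethyl-8-(3-methylbut-2-en-1-yl)-2H-chromen-6-yl]-2-[4-(methoxymethoxy)phenyl]ethane-1,2-dione | COCOc1c(C(=O)C(=O)c2ccc(OCOC)cc2)c(OC)c(CC=C(C)C)c2OC(C)(C)C=Cc12
A2 | alternative 1 | 1,4-dimethylpiperazine-2,3-dione | CN1CCN(C)C(=O)C1=O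
A3 | alternative 1 | 6-lithio-7-methoxy-5-(methoxymethoxy)-2,2-dimethyl-8-(3-methylbut-2-enyl)-2H-chromene | [Li]c1c(OC)c(CC=C(C)C)c2OC(C)(C)C=Cc2c1OCOC
A4 | alternative 1 | 4-(methoxymethoxy)phenyllithium | [Li]c1ccc(OCOC)cc1
A5 | alternative 2 | 1-[4-hydroxy-2-methoxy-6-(4-methoxybenzyloxy)-3-(3-methylbut-2-enyl)phenyl]-2,2-dimethoxy-2-[4-(methoxymethoxy)phenyl]ethanone | COc1c(CC=C(C)C)c(O)cc(OCc2ccc(OC)cc2)c1C(=O)C(OC)(OC)c1ccc(OCOC)cc1
A6 | alternative 2 | 1-(4-methoxybenzyloxy)-3-(tert-butyldimethylsiloxy)-4-(3-methylbut-2-enyl)cyclohexa-1,3-diene | COc1ccc(COC2=CC(O[Si](C)(C)C(C)(C)C)=C(CC=C(C)C)CC2)cc1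
A7 | alternative 2 | 1,1,4-trimethoxy-1-[4-(methoxymethoxy)phenyl]but-3-yn-2-one | COC#CC(=O)C(OC)(OC)c1ccc(OCOC)cc1
A8 | alternative 2 | ethene | C=C
A9 | alternative 3 | 1-[2,4-dihydroxy-6-methoxy-5-(3-methylbut-2-enyl)phenyl]-2,2-dimethoxy-2-[4-(methoxymethoxy)phenyl]ethanone | COc1c(CC=C(C)C)c(O)cc(O)c1C(=O)C(OC)(OC)c1ccc(OCOC)cc1
A10 | alternative 3 | 3-{2,2-dimethoxy-2-[4-(methoxymethoxy)phenyl]acetyl}-4-methoxy-6-methyl-5-(3-methylbut-2-enyl)-2H-pyran-2-one | COc1c(CC=C(C)C)c(C)oc(=O)c1C(=O)C(OC)(OC)c1ccc(OCOC)cc1
A11 | alternative 3 | magnesium dimethoxide | CO[Mg]OC
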